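Retrosynthesis: after the ten benzyl ethers are added and a C4 oxygen is reinstated, O1–C8a and C4a–C4 of the epicatechin half are cut together. The C2–C3 bond of that half is cut next, and the C6'–C8 biaryl bond last.
Enabling feature: in the epicatechin half, ring A is fused to ring C through the adjacent atoms C8a (bonded to O1) and C4a (bonded to C4). Removing both bonds leaves a benzyne. Its oxygens at C5 (next to C4a) and C7 bias it so that oxygen goes to C8a and carbon to C4a.
Forward: the catechin half is used intact, brominated at C8 and coupled to ring B of the upper half. A glycolate aldol adds C2–C3–C4, one aryne annulation installs ring A and closes ring C, C4 is deoxygenated, and all benzyl groups are removed.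
Stereochemistry: 2R,3S of the lower half comes from (+)-catechin. C2 and C3 of the upper half come from an Evans syn aldol with the (S)-4-benzyl auxiliary and are carried unchanged, because the C2–O bond is never broken.

Key step: step 14

Assumption: the target SMILES defines no axial chirality at the C6'–C8 bond, so the axis is treated as not fixed. Hindered intermediates may exist as interconverting rotamers, which does not affect the four carbon stereocentres.
Abbreviation: "penta-O-benzylcatechin-8-yl" = (2R,3S)-3,5,7-tris(benzyloxy)-2-[3,4-bis(benzyloxy)phenyl]chroman-8-yl.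

Step 1
Reactants: 1 (+)-catechin
Product: 2 5,7,3',4'-tetra-O-benzyl-(+)-catechin (2R,3S; 3-OH free)
Conditions: BnBr, K2CO3, DMF, 0 °C → rt
Reagents that add atoms: benzyl bromide, BrCc1ccccc1
Why: Williamson etherification in which carbonate deprotonates only the four phenols, so the C3 alcohol and both stereocentres stay untouched.

Step 2
Reactants: 2 5,7,3',4'-tetra-O-benzyl-(+)-catechin
Product: 3 3,5,7,3',4'-penta-O-benzyl-(+)-catechin (2R,3S)
Conditions: NaH, BnBr, DMF, 0 °C → rt
Reagents that add atoms: benzyl bromide, BrCc1ccccc1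
Why: Williamson etherification of the secondary alkoxide, safe for C2 because no free phenol remains that could open ring C.

Step 3
Reactants: 3 3,5,7,3',4'-penta-O-benzyl-(+)-catechin
Product: 4 8-bromo-3,5,7,3',4'-penta-O-benzyl-(+)-catechin (2R,3S)
Conditions: NBS, CH2Cl2, −78 °C → rt
Reagents that add atoms: N-bromosuccinimide, O=C1CCC(=O)N1Br
Why: Electrophilic aromatic bromination with one equivalent of NBS takes C8, the most nucleophilic position of the benzylated phloroglucinol ring in flavan-3-ols.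

Step 4
Reactants: 5 3,4-bis(benzyloxy)benzaldehyde
Product: 6 4,5-bis(benzyloxy)-2-bromobenzaldehyde
Conditions: Br2, NaOAc, AcOH, rt
Reagents that add atoms: bromine, BrBr
Why: Electrophilic aromatic bromination goes para to the 3-benzyloxy group (old C6, ortho to the formyl group), as with other 3,4-dialkoxybenzaldehydes, and acetate buffers the HBr so the benzyl ethers survive.

Step 5
Reactants: 6 4,5-bis(benzyloxy)-2-bromobenzaldehyde
Product: 7 4,5-bis(benzyloxy)-2-(4,4,5,5-tetramethyl-1,3,2-dioxaborolan-2-yl)benzaldehyde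
Conditions: B2pin2, PdCl2(dppf) (cat.), KOAc, 1,4-dioxane, 90 °C
Reagents that add atoms: bis(pinacolato)diboron, CC1(C)OB(OC1(C)C)B1OC(C)(C)C(C)(C)O1
Why: Miyaura borylation tolerates the aldehyde and the benzyl ethers, and the weak base acetate prevents homocoupling.

Step 6
Reactants: 4 8-bromo-3,5,7,3',4'-penta-O-benzyl-(+)-catechin; 7 4,5-bis(benzyloxy)-2-(4,4,5,5-tetramethyl-1,3,2-dioxaborolan-2-yl)benzaldehyde
Product: 8 4,5-bis(benzyloxy)-2-(penta-O-benzylcatechin-8-yl)benzaldehyde
Conditions: Pd(OAc)2 (cat.), SPhos, K3PO4, toluene/H2O, 90 °C (7 in excess)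
Reagents that add atoms: none
Why: Suzuki–Miyaura coupling in which the bulky, electron-rich biarylphosphine helps zerovalent palladium insert into the hindered C8–Br bond and favours reductive elimination to the tri-ortho-substituted biaryl, forming C6'–C8.

Step 7
Reactants: 9 (S)-4-benzyloxazolidin-2-one; 10 benzyloxyacetyl chloride
Product: 12 (S)-4-benzyl-3-(benzyloxyacetyl)oxazolidin-2-one, via lithium oxazolidinide 11 (not isolated)
Conditions: n-BuLi, THF, −78 °C; then 10, −78 → 0 °C
Reagents that add atoms: none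
Why: N-acylation of the lithiated oxazolidinone by the acid chloride is the standard loading of an Evans auxiliary and leaves its stereocentre untouched.

Step 8
Reactants: 12 (S)-4-benzyl-3-(benzyloxyacetyl)oxazolidin-2-one; 8 4,5-bis(benzyloxy)-2-(penta-O-benzylcatechin-8-yl)benzaldehyde
Product: 15 (4S)-4-benzyl-3-{(2S,3R)-2-(benzyloxy)-3-hydroxy-3-[4,5-bis(benzyloxy)-2-(penta-O-benzylcatechin-8-yl)phenyl]propanoyl}oxazolidin-2-one, via Z-boron enolate 13 (not isolated), via boron aldolate 14 (not isolated)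
Conditions: 12 (excess), Bu2BOTf, Et3N, CH2Cl2, −78 → 0 °C; then 8, −78 → 0 °C; H2O2, MeOH, pH 7 buffer, 0 °C
Reagents that add atoms: none
Why: Evans syn aldol reaction, in which soft enolisation gives the Z-boron enolate and a closed Zimmerman–Traxler chair reacts on the enolate face away from the benzyl group of the (S)-auxiliary, setting (2S,3R), the future C3 and C2 of the epicatechin half in the cis relation.

Step 9
Reactants: 15 the syn aldol imide
Product: 16 methyl (2S,3R)-2-(benzyloxy)-3-hydroxy-3-[4,5-bis(benzyloxy)-2-(penta-O-benzylcatechin-8-yl)phenyl]propanoate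
Conditions: NaOMe, MeOH/CH2Cl2, −15 °C, short contact; AcOH quench
Reagents that add atoms: sodium methoxide, [Na+].[O-]C
Why: Methanolysis (transesterification) of the imide occurs at the exocyclic carbonyl, which the α-benzyloxy group activates, and the cold, protic, brief treatment should keep the aldol from cleaving or epimerising.

Step 10
Reactants: 16 the syn hydroxy ester
Product: 17 methyl (2S,3R)-2-(benzyloxy)-3-(trimethylsilyloxy)-3-[4,5-bis(benzyloxy)-2-(penta-O-benzylcatechin-8-yl)phenyl]propanoate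
Conditions: TMSCl, imidazole, CH2Cl2, 0 °C
Reagents that add atoms: chlorotrimethylsilane, C[Si](C)(C)Cl
Why: Imidazole-promoted O-silylation masks the only O–H, so the annulation runs without a proton source and the alkoxide is released only on demand.

Step 11
Reactants: 18 3,5-bis(benzyloxy)phenol
Product: 19 3,5-bis(benzyloxy)-2-bromophenol
Conditions: NBS, CH2Cl2, −78 → 0 °C
Reagents that add atoms: N-bromosuccinimide, O=C1CCC(=O)N1Br
Why: Electrophilic aromatic bromination with one equivalent of NBS should take one of the two equivalent positions ortho to the hydroxyl and para to a benzyloxy group, the third free position being shielded between two benzyloxy groups.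

Step 12
Reactants: 19 3,5-bis(benzyloxy)-2-bromophenol
Product: 20 [3,5-bis(benzyloxy)-2-bromophenoxy]trimethylsilane
Conditions: (Me3Si)2NH, THF, 65 °C; volatiles removed in vacuo
Reagents that add atoms: hexamethyldisilazane, C[Si](C)(C)N[Si](C)(C)C
Why: O-silylation of the phenol with the disilazane gives only ammonia beside the product, so the moisture-sensitive aryl silyl ether can be used after evaporation.

Step 13
Reactants: 20 [3,5-bis(benzyloxy)-2-bromophenoxy]trimethylsilane
Product: 23 3,5-bis(benzyloxy)-2-(trimethylsilyl)phenyl trifluoromethanesulfonate, via aryllithium 21 (not isolated), via lithium phenoxide 22 (not isolated)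
Conditions: n-BuLi, THF, −78 °C; then Tf2O, −78 °C
Reagents that add atoms: trifluoromethanesulfonic anhydride, O=S(=O)(OS(=O)(=O)C(F)(F)F)C(F)(F)F
Why: Bromine–lithium exchange outruns attack on the benzyl ethers at −78 °C, the aryllithium undergoes a retro-Brook 1,3-shift of silicon from oxygen to carbon, and the resulting phenoxide is triflated, the standard entry to o-silylaryl triflates.

Step 14
Reactants: 17 the silyl-masked syn hydroxy ester; 23 3,5-bis(benzyloxy)-2-(trimethylsilyl)phenyl trifluoromethanesulfonate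
Product: 27 (2R,3S)-3,5,7-tris(benzyloxy)-2-[4,5-bis(benzyloxy)-2-(penta-O-benzylcatechin-8-yl)phenyl]chroman-4-one (2,3-cis), via potassium alkoxide 24 (not isolated), via aryne 25 (not isolated), via aryl anion 26 (not isolated)
Conditions: 23 (about 2 equiv), KF, 18-crown-6, 4 Å MS, THF, −10 °C → rt
Reagents that add atoms: none
Why: Proposed new method: fluoride strips the silyl group from carbon in 23, where loss of triflate gives aryne 25, and from oxygen in 17, which frees alkoxide 24; 24 adds to the aryne terminus farther from the adjacent benzyloxy substituent (O1–C8a), and the resulting aryl anion 26, located at the future C4a beside that substituent, attacks the ester carbon (C4a–C4) and expels methoxide. The closest known reaction type is the fluoride-triggered aryne insertion with acyl capture that converts salicylate esters into xanthones, whereas an aliphatic β-oxy ester as the oxygen nucleophile has not been shown. Ring C is the only ring closed, by a 6-exo-trig attack on the ester carbonyl. No stereocentre is formed: the C2–O bond is never broken and C3 is a spectator, so the syn (2S,3R) relationship in 17 should reappear as the 2,3-cis (2R,3S) relationship in 27. The regioselectivity needed comes from the bond-angle distortion of a 3-alkoxyaryne, which sends nucleophiles to C1 and outweighs the weak opposite bias of the second benzyloxy group at C5 of the aryne. Acyl capture has to beat protonation and the base-sensitive C2–C3 array has to survive, which is secured because 17 carries no O–H (silyl ether, dry THF) and because 17 and 23 act as silyl donors that turn the expelled methoxide into MeOSiMe3 while releasing the next alkoxide or aryne, so that neither alkoxide nor methoxide builds up to drive retro-aldol cleavage or C3 epimerisation.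

Step 15
Reactants: 27 the 2,3-cis flavan-4-one
Product: 28 (2R,3R)-3,5,7-tris(benzyloxy)-2-[4,5-bis(benzyloxy)-2-(penta-O-benzylcatechin-8-yl)phenyl]chroman-4-ol (C4 configuration not defined)
Conditions: NaBH4, THF/MeOH, −10 → 0 °C
Reagents that add atoms: none
Why: Borohydride reduction of the aryl ketone, run cold so that C3 is not enolised; hydride should approach anti to the axial 3-benzyloxy group, but either C4 epimer serves because C4 becomes a CH2 in the next step.

Step 16
Reactants: 28 the flavan-4-ol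
Product: 29 (2R,3R)-3,5,7-tris(benzyloxy)-2-[4,5-bis(benzyloxy)-2-(penta-O-benzylcatechin-8-yl)phenyl]chroman (deca-O-benzyl ether of the target)
Conditions: Et3SiH (large excess), CF3CO2H, CH2Cl2, −40 → 0 °C
Reagents that add atoms: none
Why: Ionic hydrogenation, in which the acid ionises the C4 alcohol to a benzylic cation stabilised by O1 and the oxygens at C5 and C7, and the excess silane delivers hydride, erasing the C4 stereocentre without involving C2 or C3.

Step 17
Reactants: 29 the deca-O-benzyl ether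
Product: 30 epicatechin-(6'→8)-catechin, the target (upper half 2R,3R; lower half 2R,3S)
Conditions: H2 (1 atm), Pd(OH)2/C, THF/MeOH, rt
Reagents that add atoms: none
Why: Catalytic hydrogenolysis removes all ten benzyl ethers under neutral conditions that normally leave the cyclic C2–O1 bonds and the stereocentres of flavan-3-ols intact.

Compound list
1 | (+)-catechin, (2R,3S)-2-(3,4-dihydroxyphenyl)chroman-3,5,7-triol | O[C@H]1Cc2c(O)cc(O)cc2O[C@@H]1c1ccc(O)c(O)c1 | starting material
2 | 5,7,3',4'-tetra-O-benzyl-(+)-catechin | c3c(OCc9ccccc9)cc(OCc9ccccc9)c4c3O[C@H](c3ccc(OCc9ccccc9)c(OCc9ccccc9)c3)[C@@H](O)C4 | intermediate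
3 | 3,5,7,3',4'-penta-O-benzyl-(+)-catechin | c3c(OCc9ccccc9)cc(OCc9ccccc9)c4c3O[C@H](c3ccc(OCc9ccccc9)c(OCc9ccccc9)c3)[C@@H](OCc9ccccc9)C4 | intermediate
4 | 8-bromo-3,5,7,3',4'-penta-O-benzyl-(+)-catechin | Brc3c(OCc9ccccc9)cc(OCc9ccccc9)c4c3O[C@H](c3ccc(OCc9ccccc9)c(OCc9ccccc9)c3)[C@@H](OCc9ccccc9)C4 | intermediate
5 | 3,4-bis(benzyloxy)benzaldehyde | O=Cc1ccc(OCc2ccccc2)c(OCc2ccccc2)c1 | starting material
6 | 4,5-bis(benzyloxy)-2-bromobenzaldehyde | O=Cc1cc(OCc9ccccc9)c(OCc9ccccc9)cc1Br | intermediate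
7 | 4,5-bis(benzyloxy)-2-(4,4,5,5-tetramethyl-1,3,2-dioxaborolan-2-yl)benzaldehyde | O=Cc1cc(OCc9ccccc9)c(OCc9ccccc9)cc1B2OC(C)(C)C(C)(C)O2 | intermediate
8 | 4,5-bis(benzyloxy)-2-(penta-O-benzylcatechin-8-yl)benzaldehyde | O=Cc1cc(OCc9ccccc9)c(OCc9ccccc9)cc1-c3c(OCc9ccccc9)cc(OCc9ccccc9)c4c3O[C@H](c3ccc(OCc9ccccc9)c(OCc9ccccc9)c3)[C@@H](OCc9ccccc9)C4 | intermediate
9 | (S)-4-benzyloxazolidin-2-one | O=C1N[C@@H](Cc2ccccc2)CO1 | starting material
10 | benzyloxyacetyl chloride | O=C(Cl)COCc1ccccc1 | starting material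
11 | lithium salt of 9 (formed in the flask) | [Li]N1[C@@H](Cc2ccccc2)COC1=O | intermediate
12 | (S)-4-benzyl-3-(benzyloxyacetyl)oxazolidin-2-one | O=C(COCc1ccccc1)N1[C@@H](Cc2ccccc2)COC1=O | intermediate
13 | (Z)-dibutylboron enolate of 12 (formed in the flask) | CCCCB(CCCC)O/C(=C\OCc1ccccc1)N1[C@@H](Cc2ccccc2)COC1=O | intermediate
14 | dibutylboron aldolate of 15 (formed in the flask) | CCCCB(CCCC)O[C@H](c1cc(OCc9ccccc9)c(OCc9ccccc9)cc1-c3c(OCc9ccccc9)cc(OCc9ccccc9)c4c3O[C@H](c3ccc(OCc9ccccc9)c(OCc9ccccc9)c3)[C@@H](OCc9ccccc9)C4)[C@H](OCc9ccccc9)C(=O)N1[C@@H](Cc2ccccc2)COC1=O | intermediate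
15 | (4S)-4-benzyl-3-{(2S,3R)-2-(benzyloxy)-3-hydroxy-3-[4,5-bis(benzyloxy)-2-(penta-O-benzylcatechin-8-yl)phenyl]propanoyl}oxazolidin-2-one | O[C@H](c1cc(OCc9ccccc9)c(OCc9ccccc9)cc1-c3c(OCc9ccccc9)cc(OCc9ccccc9)c4c3O[C@H](c3ccc(OCc9ccccc9)c(OCc9ccccc9)c3)[C@@H](OCc9ccccc9)C4)[C@H](OCc9ccccc9)C(=O)N1[C@@H](Cc2ccccc2)COC1=O | intermediate
16 | methyl (2S,3R)-2-(benzyloxy)-3-hydroxy-3-[4,5-bis(benzyloxy)-2-(penta-O-benzylcatechin-8-yl)phenyl]propanoate | O[C@H](c1cc(OCc9ccccc9)c(OCc9ccccc9)cc1-c3c(OCc9ccccc9)cc(OCc9ccccc9)c4c3O[C@H](c3ccc(OCc9ccccc9)c(OCc9ccccc9)c3)[C@@H](OCc9ccccc9)C4)[C@H](OCc9ccccc9)C(=O)OC | intermediate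
17 | methyl (2S,3R)-2-(benzyloxy)-3-(trimethylsilyloxy)-3-[4,5-bis(benzyloxy)-2-(penta-O-benzylcatechin-8-yl)phenyl]propanoate | C[Si](C)(C)O[C@H](c1cc(OCc9ccccc9)c(OCc9ccccc9)cc1-c3c(OCc9ccccc9)cc(OCc9ccccc9)c4c3O[C@H](c3ccc(OCc9ccccc9)c(OCc9ccccc9)c3)[C@@H](OCc9ccccc9)C4)[C@H](OCc9ccccc9)C(=O)OC | intermediate
18 | 3,5-bis(benzyloxy)phenol | Oc1cc(OCc2ccccc2)cc(OCc2ccccc2)c1 | starting material
19 | 3,5-bis(benzyloxy)-2-bromophenol | Oc1cc(OCc9ccccc9)cc(OCc9ccccc9)c1Br | intermediate
20 | [3,5-bis(benzyloxy)-2-bromophenoxy]trimethylsilane | C[Si](C)(C)Oc1cc(OCc9ccccc9)cc(OCc9ccccc9)c1Br | intermediate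
21 | [3,5-bis(benzyloxy)-2-lithiophenoxy]trimethylsilane (formed in the flask) | C[Si](C)(C)Oc1cc(OCc9ccccc9)cc(OCc9ccccc9)c1[Li] | intermediate
22 | lithium 3,5-bis(benzyloxy)-2-(trimethylsilyl)phenoxide (formed in the flask) | [Li]Oc1cc(OCc9ccccc9)cc(OCc9ccccc9)c1[Si](C)(C)C | intermediate
23 | 3,5-bis(benzyloxy)-2-(trimethylsilyl)phenyl trifluoromethanesulfonate | C[Si](C)(C)c1c(OS(=O)(=O)C(F)(F)F)cc(OCc9ccccc9)cc1OCc9ccccc9 | intermediate
24 | potassium alkoxide of 16 (formed in the flask) | [K+].[O-][C@H](c1cc(OCc9ccccc9)c(OCc9ccccc9)cc1-c3c(OCc9ccccc9)cc(OCc9ccccc9)c4c3O[C@H](c3ccc(OCc9ccccc9)c(OCc9ccccc9)c3)[C@@H](OCc9ccccc9)C4)[C@H](OCc9ccccc9)C(=O)OC | intermediate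
25 | 3,5-bis(benzyloxy)benzyne, 1,2-didehydro-3,5-bis(benzyloxy)benzene (formed in the flask) | C1#CC(OCc2ccccc2)=CC(OCc2ccccc2)=C1 | intermediate
26 | O-arylated ester metallated at the future C4a (formed in the flask) | [K]c1c(OCc9ccccc9)cc(OCc9ccccc9)cc1O[C@H](c1cc(OCc9ccccc9)c(OCc9ccccc9)cc1-c3c(OCc9ccccc9)cc(OCc9ccccc9)c4c3O[C@H](c3ccc(OCc9ccccc9)c(OCc9ccccc9)c3)[C@@H](OCc9ccccc9)C4)[C@H](OCc9ccccc9)C(=O)OC | intermediate
27 | (2R,3S)-3,5,7-tris(benzyloxy)-2-[4,5-bis(benzyloxy)-2-(penta-O-benzylcatechin-8-yl)phenyl]chroman-4-one, 2,3-cis | c9ccccc9COc1cc(OCc9ccccc9)c2c(c1)O[C@H](c1cc(OCc9ccccc9)c(OCc9ccccc9)cc1-c3c(OCc9ccccc9)cc(OCc9ccccc9)c4c3O[C@H](c3ccc(OCc9ccccc9)c(OCc9ccccc9)c3)[C@@H](OCc9ccccc9)C4)[C@H](OCc9ccccc9)C2=O | intermediate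
28 | (2R,3R)-3,5,7-tris(benzyloxy)-2-[4,5-bis(benzyloxy)-2-(penta-O-benzylcatechin-8-yl)phenyl]chroman-4-ol, C4 not defined | c9ccccc9COc1cc(OCc9ccccc9)c2c(c1)O[C@H](c1cc(OCc9ccccc9)c(OCc9ccccc9)cc1-c3c(OCc9ccccc9)cc(OCc9ccccc9)c4c3O[C@H](c3ccc(OCc9ccccc9)c(OCc9ccccc9)c3)[C@@H](OCc9ccccc9)C4)[C@H](OCc9ccccc9)C2O | intermediate
29 | (2R,3R)-3,5,7-tris(benzyloxy)-2-[4,5-bis(benzyloxy)-2-(penta-O-benzylcatechin-8-yl)phenyl]chroman, deca-O-benzyl ether of the target | c9ccccc9COc1cc(OCc9ccccc9)c2c(c1)O[C@H](c1cc(OCc9ccccc9)c(OCc9ccccc9)cc1-c3c(OCc9ccccc9)cc(OCc9ccccc9)c4c3O[C@H](c3ccc(OCc9ccccc9)c(OCc9ccccc9)c3)[C@@H](OCc9ccccc9)C4)[C@H](OCc9ccccc9)C2 | intermediate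
30 | epicatechin-(6'→8)-catechin, CNP0353739.2 | Oc1cc(O)c2c(c1)O[C@H](c1cc(O)c(O)cc1-c1c(O)cc(O)c3c1O[C@H](c1ccc(O)c(O)c1)[C@@H](O)C3)[C@H](O)C2 | target

Total step count: 17. Longest linear sequence: 11 steps (1, 2, 3, 6, 8, 9, 10, 14, 15, 16, 17).

Steps most likely to fail

1. Step 14. The aryl anion may be quenched by adventitious water, or by internal proton transfer from C3–H, before it reaches the ester. The free alkoxide may also undergo retro-aldol cleavage, and C3 may epimerise under base after ring closure.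
The fallback sets out from 17 and comes back at 28. It uses only known reaction types and forms the same two bonds one after the other, with 1,3,5-trifluorobenzene as the ring A building block. Reduction of 17 with i-Bu2AlH (toluene, −78 °C) would give the α-benzyloxy-β-silyloxy aldehyde F1. Deprotonation of 1,3,5-trifluorobenzene with n-BuLi (THF, −78 °C) gives 2,4,6-trifluorophenyllithium F2, which adds to F1 to form C4a–C4 and give the silyl-protected carbinol F3 (either C4 epimer). K2CO3 in MeOH at 0 °C removes the silyl group to give the diol F4. KN(SiMe3)2 in THF/DMF (0 → 50 °C) then closes O1–C8a by intramolecular SNAr, with retention at C2 and with no carbonyl present that could allow retro-aldol cleavage, to give the 5,7-difluoroflavan-4-ol F5. BnOH/NaH in DMPU at about 100 °C finally exchanges both fluorides by SNAr and delivers 28.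

2. Step 6. Protodeboronation of the formyl-substituted boronate in the aqueous base may outrun the slow oxidative addition into the hindered, electron-rich C8–Br bond.
The fallback sets out from 4 and 6 and comes back at 8, with the roles of the partners reversed and boron avoided. Bromine–lithium exchange on 4 (n-BuLi, THF, −78 °C) would give the 8-lithio compound F6, and ZnCl2 converts it into the arylzinc chloride F7. Negishi coupling of F7 with bromoaldehyde 6 (Pd2(dba)3, SPhos, THF, 50 °C) gives 8. Oxidative addition then occurs at the formyl-activated C–Br bond of 6, and step 5 is no longer needed.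

3. Step 16. Friedel–Crafts self-condensation of the C4 cation with the free C6 and C8 positions may compete with hydride capture, and the acid may cause benzyl migration.
The fallback sets out from 28 and comes back at 29 by a radical route that avoids the cation. NaH, CS2 and MeI (THF, 0 °C) would give the S-methyl xanthate F8. Barton–McCombie deoxygenation of F8 (Bu3SnH, AIBN, toluene, 90 °C) then replaces the C4–O bond by C4–H under neutral conditions.

Further compounds
F1 | step 14 | (2S,3R)-2-(benzyloxy)-3-(trimethylsilyloxy)-3-[4,5-bis(benzyloxy)-2-(penta-O-benzylcatechin-8-yl)phenyl]propanal | C[Si](C)(C)O[C@H](c1cc(OCc9ccccc9)c(OCc9ccccc9)cc1-c3c(OCc9ccccc9)cc(OCc9ccccc9)c4c3O[C@H](c3ccc(OCc9ccccc9)c(OCc9ccccc9)c3)[C@@H](OCc9ccccc9)C4)[C@H](OCc9ccccc9)C=O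
F2 | step 14 | 2,4,6-trifluorophenyllithium | [Li]c1c(F)cc(F)cc1F
F3 | step 14 | 2-(benzyloxy)-1-(2,4,6-trifluorophenyl)-3-(trimethylsilyloxy)-3-[4,5-bis(benzyloxy)-2-(penta-O-benzylcatechin-8-yl)phenyl]propan-1-ol, C1 not defined | C[Si](C)(C)O[C@H](c1cc(OCc9ccccc9)c(OCc9ccccc9)cc1-c3c(OCc9ccccc9)cc(OCc9ccccc9)c4c3O[C@H](c3ccc(OCc9ccccc9)c(OCc9ccccc9)c3)[C@@H](OCc9ccccc9)C4)[C@H](OCc9ccccc9)C(O)c1c(F)cc(F)cc1F
F4 | step 14 | 2-(benzyloxy)-1-(2,4,6-trifluorophenyl)-3-[4,5-bis(benzyloxy)-2-(penta-O-benzylcatechin-8-yl)phenyl]propane-1,3-diol, C1 not defined | O[C@H](c1cc(OCc9ccccc9)c(OCc9ccccc9)cc1-c3c(OCc9ccccc9)cc(OCc9ccccc9)c4c3O[C@H](c3ccc(OCc9ccccc9)c(OCc9ccccc9)c3)[C@@H](OCc9ccccc9)C4)[C@H](OCc9ccccc9)C(O)c1c(F)cc(F)cc1F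
F5 | step 14 | (2R,3R)-3-(benzyloxy)-5,7-difluoro-2-[4,5-bis(benzyloxy)-2-(penta-O-benzylcatechin-8-yl)phenyl]chroman-4-ol, C4 not defined | Fc1cc(F)c2c(c1)O[C@H](c1cc(OCc9ccccc9)c(OCc9ccccc9)cc1-c3c(OCc9ccccc9)cc(OCc9ccccc9)c4c3O[C@H](c3ccc(OCc9ccccc9)c(OCc9ccccc9)c3)[C@@H](OCc9ccccc9)C4)[C@H](OCc9ccccc9)C2O
F6 | step 6 | 8-lithio-3,5,7,3',4'-penta-O-benzylcatechin | [Li]c3c(OCc9ccccc9)cc(OCc9ccccc9)c4c3O[C@H](c3ccc(OCc9ccccc9)c(OCc9ccccc9)c3)[C@@H](OCc9ccccc9)C4
F7 | step 6 | (penta-O-benzylcatechin-8-yl)zinc chloride | Cl[Zn]c3c(OCc9ccccc9)cc(OCc9ccccc9)c4c3O[C@H](c3ccc(OCc9ccccc9)c(OCc9ccccc9)c3)[C@@H](OCc9ccccc9)C4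
F8 | step 16 | O-(flavan-4-yl) S-methyl dithiocarbonate of 28 | c9ccccc9COc1cc(OCc9ccccc9)c2c(c1)O[C@H](c1cc(OCc9ccccc9)c(OCc9ccccc9)cc1-c3c(OCc9ccccc9)cc(OCc9ccccc9)c4c3O[C@H](c3ccc(OCc9ccccc9)c(OCc9ccccc9)c3)[C@@H](OCc9ccccc9)C4)[C@H](OCc9ccccc9)C2OC(=S)SC
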